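**Retrosynthetic overview** (locants: C1 = ester carbon … C9 = CH2 on the furan)
1. The last step cuts the vinyl–alkyl bond C7–C8 and the C6–CH3 bond together: enyne ester 20, Me3Al 21 and 3-(2-iodoethyl)furan 5 are joined in one flask.
2. Enabling feature: the trisubstituted C6(CH3)=C7H alkene whose methyl and C8H2 are cis. This is the footprint of a syn-methylmetalation of a terminal alkyne C6≡C7–H followed by alkylation at C7 with retention.
3. 20 comes from an E-selective Wittig reaction (C2=C3) of pent-4-ynal 19 with the α-alkyl ylide 17. 17 comes from iodide 14, whose (S) centre is set by an Evans allylation.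
4. 5 comes from 3-bromofuran and ethylene oxide.
5. No ring is formed in the route: the furan, the only ring, is bought intact in 3-bromofuran.

Key step: step 11

Remark: the SMILES is read as the (2E,6E)-diene with an (S) centre at the carbon that carries the acetoxymethyl group.

**Step 1**
Reactants: 1 3-bromofuran; 2 ethylene oxide
Product: 4 2-(furan-3-yl)ethan-1-ol, via 3-furyllithium 3 (not isolated)
Conditions: n-BuLi, THF, −78 °C; then 2, BF3·OEt2, −78 °C; H2O
Reagents that add atoms: none
Why: Br/Li exchange at −78 °C gives 3-furyllithium, which opens BF3-activated ethylene oxide (organolithium epoxide opening) before lithium can migrate to C2 of the furan.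

**Step 2**
Reactants: 4 2-(furan-3-yl)ethan-1-ol
Product: 5 3-(2-iodoethyl)furan
Conditions: I2, PPh3, imidazole, CH2Cl2, 0 °C
Reagents that add atoms: iodine, II
Why: Appel-type iodination converts the primary alcohol into the iodide under near-neutral conditions that the acid-sensitive furan should tolerate.

**Step 3**
Reactants: 6 (R)-4-benzyl-3-propionyloxazolidin-2-one; 7 allyl iodide
Product: 9 (R)-4-benzyl-3-[(S)-2-methylpent-4-enoyl]oxazolidin-2-one, via sodium enolate 8 (not isolated)
Conditions: NaHMDS, THF, −78 °C; then 7, −78 → −45 °C
Reagents that add atoms: none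
Why: Evans asymmetric alkylation: allyl iodide attacks the chelated (Z)-sodium enolate on the face opposite the benzyl group at C4 of the auxiliary, which sets the (S) methyl-bearing centre.

**Step 4**
Reactants: 9 (R)-4-benzyl-3-[(S)-2-methylpent-4-enoyl]oxazolidin-2-one
Product: 10 (S)-2-methylpent-4-en-1-ol
Conditions: LiBH4, H2O (1 equiv), Et2O, 0 °C
Reagents that add atoms: none
Why: Reductive cleavage of the N-acyl oxazolidinone by LiBH4 attacks the exocyclic carbonyl and should release the primary alcohol without epimerisation, the auxiliary being recovered.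

**Step 5**
Reactants: 10 (S)-2-methylpent-4-en-1-ol
Product: 11 (S)-2-methylpent-4-en-1-yl acetate
Conditions: Ac2O, pyridine, DMAP (cat.), CH2Cl2, 0 °C → rt
Reagents that add atoms: acetic anhydride, CC(=O)OC(C)=O
Why: DMAP-catalysed acetylation of the primary alcohol installs the acetate of the target early, which also lowers the volatility of the C6 unit.

**Step 6**
Reactants: 11 (S)-2-methylpent-4-en-1-yl acetate
Product: 13 (S)-5-hydroxy-2-methylpentyl acetate, via B-alkyl-9-BBN 12 (not isolated)
Conditions: 9-BBN, THF, 0 °C → rt; then 30% H2O2, 3 M aq NaOAc, 0 °C → rt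
Reagents that add atoms: hydrogen peroxide, OO
Why: Anti-Markovnikov hydroboration of the terminal alkene with 9-BBN followed by buffered peroxide oxidation should give the primary alcohol while the acetate survives the weakly basic medium.

**Step 7**
Reactants: 13 (S)-5-hydroxy-2-methylpentyl acetate
Product: 14 (S)-5-iodo-2-methylpentyl acetate
Conditions: I2, PPh3, imidazole, CH2Cl2, 0 °C → rt
Reagents that add atoms: iodine, II
Why: Appel-type iodination of the primary alcohol leaves the acetate and the remote stereocentre untouched.

**Step 8**
Reactants: 14 (S)-5-iodo-2-methylpentyl acetate; 15 methyl (triphenylphosphoranylidene)acetate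
Product: 17 methyl (6S)-7-acetoxy-6-methyl-2-(triphenyl-λ5-phosphanylidene)heptanoate, via phosphonium iodide 16 (not isolated)
Conditions: 15 (2 equiv), EtOAc, reflux; precipitated phosphonium salt filtered off
Reagents that add atoms: none
Why: C-alkylation of the stabilised ylide by the primary iodide gives salt 16, which the second equivalent of 15 deprotonates (transylidation) as the parent phosphonium iodide precipitates, and the base-free medium spares the acetate.

**Step 9**
Reactants: 18 pent-4-yn-1-ol
Product: 19 pent-4-ynal
Conditions: Dess–Martin periodinane, CH2Cl2, 0 °C → rt; concentrated cold and used at once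
Reagents that add atoms: none
Why: Dess–Martin oxidation should stop cleanly at the volatile aldehyde and leave the terminal alkyne alone.

**Step 10**
Reactants: 19 pent-4-ynal; 17 methyl (6S)-7-acetoxy-6-methyl-2-(triphenyl-λ5-phosphanylidene)heptanoate
Product: 20 methyl (2E)-2-[(4S)-5-acetoxy-4-methylpentyl]hept-2-en-6-ynoate
Conditions: CH2Cl2, 40 °C
Reagents that add atoms: none
Why: Wittig olefination with an ester-stabilised α-alkyl ylide passes through the trans-oxaphosphetane and should give the (E)-enoate (CO2Me trans to C4H2) under neutral conditions.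

**Step 11**
Reactants: 20 methyl (2E)-2-[(4S)-5-acetoxy-4-methylpentyl]hept-2-en-6-ynoate; 21 trimethylaluminium; 5 3-(2-iodoethyl)furan
Product: 24 methyl (2E,6E)-2-[(4S)-5-acetoxy-4-methylpentyl]-9-(furan-3-yl)-6-methylnona-2,6-dienoate, via alkenylalane 22 (not isolated), via alkenylzinc chloride 23 (not isolated)
Conditions: 21 (4 equiv), Cp2ZrCl2 (20 mol%), H2O (1.5 equiv), CH2Cl2, −23 °C; volatiles removed in vacuo, 0 °C; THF, ZnCl2 (1.2 equiv), 0 °C; then 5 (2 equiv), Pd2(dba)3 (2 mol%), PCyp3 (8 mol%), N-methylimidazole, THF/NMP, 60 °C
Reagents that add atoms: none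
Why: Proposed new method: Zr-catalysed syn-methylalumination of the terminal alkyne (C6≡C7–H) of 20 places CH3 on C6 and aluminium on C7 on the same side to give 22, ZnCl2 exchanges Al for Zn (23), and a Pd(0)/PCyp3 catalyst adds oxidatively to the primary iodide 5 (SN2-type), transmetalates with 23 and reductively eliminates to form the C7–C8 bond with retention of alkene geometry. The closest known reaction types are the one-pot Negishi carboalumination/Pd cross-coupling of alkenylalanes with aryl, alkenyl, allyl and benzyl halides under ZnCl2 co-catalysis and the Pd/trialkylphosphine Negishi coupling of alkenylzinc halides with unactivated primary alkyl halides that carry β-hydrogens; what is new is their merger in one flask on an ester-bearing alkyne. No ring is closed and no stereocentre is created, and the remote (S) centre is not touched. The one new stereoelement, the 6E alkene with CH3 cis to C8H2, follows from the syn stereospecificity of the carbometalation and the retentive transmetalation and reductive elimination. The step needs regioselective methyl delivery to the internal alkyne carbon, which the unbranched terminal alkyne secures, and chemoselectivity over the methyl ester, the enoate and the acetate, which the low temperature of the water-accelerated methylalumination, the removal of excess Me3Al before heating and the low electrophilicity of an α,β-disubstituted enoate towards alkenylzinc reagents should secure, while the E geometry of 22 and 23 keeps the C7–metal bond pointing away from C3, so that cyclisation onto the enoate would need a trans-cyclopentene. Coupling must also outrun β-hydride elimination of the 2-(furan-3-yl)ethylpalladium intermediate, which the electron-rich, bulky PCyp3 ligand is chosen to secure.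

**Compound list**
1 | 3-bromofuran | Brc1ccoc1 | starting material
2 | ethylene oxide | C1CO1 | starting material
3 | 3-furyllithium | [Li]c1ccoc1 | intermediate
4 | 2-(furan-3-yl)ethan-1-ol | OCCc1ccoc1 | intermediate
5 | 3-(2-iodoethyl)furan | ICCc1ccoc1 | intermediate
6 | (R)-4-benzyl-3-propionyloxazolidin-2-one | CCC(=O)N1[C@H](Cc2ccccc2)COC1=O | starting material
7 | allyl iodide (3-iodoprop-1-ene) | C=CCI | starting material
8 | sodium (Z)-enolate of 6 | C/C=C(\[O-])N1[C@H](Cc2ccccc2)COC1=O.[Na+] | intermediate
9 | (R)-4-benzyl-3-[(S)-2-methylpent-4-enoyl]oxazolidin-2-one | C=CC[C@H](C)C(=O)N1[C@H](Cc2ccccc2)COC1=O | intermediate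
10 | (S)-2-methylpent-4-en-1-ol | C=CC[C@H](C)CO | intermediate
11 | (S)-2-methylpent-4-en-1-yl acetate | C=CC[C@H](C)COC(C)=O | intermediate
12 | (S)-5-(9-borabicyclo[3.3.1]nonan-9-yl)-2-methylpentyl acetate | B1(CCC[C@H](C)COC(C)=O)C2CCCC1CCC2 | intermediate
13 | (S)-5-hydroxy-2-methylpentyl acetate | OCCC[C@H](C)COC(C)=O | intermediate
14 | (S)-5-iodo-2-methylpentyl acetate | ICCC[C@H](C)COC(C)=O | intermediate
15 | methyl (triphenylphosphoranylidene)acetate | COC(=O)C=P(c1ccccc1)(c1ccccc1)c1ccccc1 | starting material
16 | [(6S)-7-acetoxy-1-methoxy-6-methyl-1-oxoheptan-2-yl]triphenylphosphonium iodide (both epimers at C2) | COC(=O)C(CCC[C@H](C)COC(C)=O)[P+](c1ccccc1)(c1ccccc1)c1ccccc1.[I-] | intermediate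
17 | methyl (6S)-7-acetoxy-6-methyl-2-(triphenyl-λ5-phosphanylidene)heptanoate | COC(=O)C(CCC[C@H](C)COC(C)=O)=P(c1ccccc1)(c1ccccc1)c1ccccc1 | intermediate
18 | pent-4-yn-1-ol | C#CCCCO | starting material
19 | pent-4-ynal | C#CCCC=O | intermediate
20 | methyl (2E)-2-[(4S)-5-acetoxy-4-methylpentyl]hept-2-en-6-ynoate | COC(=O)/C(=C/CCC#C)CCC[C@H](C)COC(C)=O | intermediate
21 | trimethylaluminium | C[Al](C)C | starting material
22 | methyl (2E,6E)-2-[(4S)-5-acetoxy-4-methylpentyl]-7-(dimethylalumanyl)-6-methylhepta-2,6-dienoate | COC(=O)/C(=C/CC/C(C)=C/[Al](C)C)CCC[C@H](C)COC(C)=O | intermediate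
23 | methyl (2E,6E)-2-[(4S)-5-acetoxy-4-methylpentyl]-7-(chlorozincio)-6-methylhepta-2,6-dienoate | COC(=O)/C(=C/CC/C(C)=C/[Zn]Cl)CCC[C@H](C)COC(C)=O | intermediate
24 | methyl (2E,6E)-2-[(4S)-5-acetoxy-4-methylpentyl]-9-(furan-3-yl)-6-methylnona-2,6-dienoate | COC(=O)/C(=C/CC/C(C)=C/CCc1ccoc1)CCC[C@H](C)COC(C)=O | target

**Totals**
Total steps: 11. Longest linear sequence: 8 steps (6 → 9 → 10 → 11 → 13 → 14 → 17 → 20 → 24; steps 3–8, 10 and 11).

**Steps most likely to fail**

Step 11 (proposed new method). Carbonyl-bound aluminium may stall the methylalumination or transfer methyl to the ester or acetate, and β-hydride elimination or methyl transfer may outrun the alkenyl–alkyl coupling. The fallback uses only known chemistry and keeps aluminium away from the esters. It sets out from 18 and comes back at 24. Zr-catalysed methylalumination of 18 with 21 (the alcohol carried as its aluminium alkoxide) and iodine quench should give (E)-5-iodo-4-methylpent-4-en-1-ol F1. Dess–Martin oxidation should give (E)-5-iodo-4-methylpent-4-enal F2. Wittig reaction with 17 should give methyl (2E,6E)-2-[(4S)-5-acetoxy-4-methylpentyl]-7-iodo-6-methylhepta-2,6-dienoate F3. Iodide 5 is converted with zinc dust and LiCl in THF into [2-(furan-3-yl)ethyl]zinc iodide F4, which is joined to F3 by a Pd-catalysed alkyl–alkenyl Negishi coupling (PdCl2(dppf), THF, rt) to form the same C7–C8 bond and give 24.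

Step 8. C-alkylation of the stabilised ylide by an unactivated primary iodide may be slow, with competing O-alkylation or incomplete transylidation. The fallback sets out from 14 and comes back at 20. Trimethyl phosphonoacetate (NaH, DMF) is alkylated with 14 to give methyl (6S)-7-acetoxy-2-(dimethoxyphosphoryl)-6-methylheptanoate F5 as a mixture of epimers at C2. A Horner–Wadsworth–Emmons reaction of F5 with 19 (LiCl, DBU, MeCN) should give 20; the E selectivity is expected to be lower than in the Wittig route, so the geometric isomers would be separated by chromatography.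

Step 1. Lithium may migrate from C3 to C2 of the furan on warming, and the epoxide opening may be incomplete. The fallback sets out from 1 and comes back at 4. Suzuki–Miyaura vinylation of 1 with potassium vinyltrifluoroborate (PdCl2(dppf), Cs2CO3, THF/H2O) should give 3-vinylfuran F6, handled in solution. Anti-Markovnikov hydroboration with 9-BBN gives 9-[2-(furan-3-yl)ethyl]-9-borabicyclo[3.3.1]nonane F7, and oxidation with H2O2/NaOH gives 4.

Further compounds
F1 | step 11 | (E)-5-iodo-4-methylpent-4-en-1-ol | OCCC/C(C)=C/I
F2 | step 11 | (E)-5-iodo-4-methylpent-4-enal | O=CCC/C(C)=C/I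
F3 | step 11 | methyl (2E,6E)-2-[(4S)-5-acetoxy-4-methylpentyl]-7-iodo-6-methylhepta-2,6-dienoate | COC(=O)/C(=C/CC/C(C)=C/I)CCC[C@H](C)COC(C)=O
F4 | step 11 | [2-(furan-3-yl)ethyl]zinc iodide | I[Zn]CCc1ccoc1
F5 | step 8 | methyl (6S)-7-acetoxy-2-(dimethoxyphosphoryl)-6-methylheptanoate | COC(=O)C(CCC[C@H](C)COC(C)=O)P(=O)(OC)OC
F6 | step 1 | 3-vinylfuran | C=Cc1ccoc1
F7 | step 1 | 9-[2-(furan-3-yl)ethyl]-9-borabicyclo[3.3.1]nonane | B1(CCc2ccoc2)C2CCCC1CCC2
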